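## The problem

- The target **30** is an elemane-type lactone on a single cyclohexane. Its ring carbons are, in order, the quaternary C10 (methyl C14, vinyl C1=C2), C9H2, the acylated carbinol C8, the lactone-fused pair C7/C6, and C5 carrying the C4(=C3H2)C15H2OH arm. The γ-lactone is C6–O–C12(=O)–C11(C13H3)–C7, and O8 carries a (3'S)-3,4-dihydroxy-2-methylenebutanoyl group (C1'–C4').
- C5, C6, C7 and C8 are all-trans, so in the chair every one of their substituents is equatorial. At C10 the methyl is axial and the vinyl equatorial. On the lactone, the C13 methyl lies cis to H7 (11R).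
- Only C10, C11 and C3' need an outside source of chirality. C5–C8 can be relayed from C10, because the all-equatorial array is the stable one and C5, C7 and C8 are each epimerisable at some stage.
- That relay depends on which C10 substituent goes axial. Methyl and a CH(OR)2 group differ little in size, so this is the soft point of any plan that sets C10 first.
- C10 is quaternary, has no neighbouring functional group in the target, and sits next to the stereogenic C5. It is the hardest centre to make enantioselectively.
- Fragile features are the acrylate, and its free 3',4'-diol, which under base lactonises onto its own ester and expels the C8 alcohol. Every intermediate with an oxygen β to a carbonyl (O8 to a C6 ketone, O6 to a C4 carbonyl) is open to E1cB loss.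
- The enabling feature is the oxygenation pattern: C6 and C8 are both oxygenated, C7 lies between them, and C5 bears the carboxyl-level carbon C4. C4–C5–C6–C7 is therefore an acetoacetate and C8–C9–C10(C14)(C1) a β,β-disubstituted enal, so the ring is their sum through a Michael addition at C10 and an aldol addition at C8.

## Retrosynthesis

**C8–O acyl bond.** Target **30** is cut first at the ester, giving the ring alcohol **21** and the acetonide-protected acid **27** (coupled through mixed anhydride **28** to **29**). The side chain is the most fragile part, so it is attached last. O15 must be masked while O8 is acylated, and a primary TBS ether is chosen because it leaves in the same mild acid that opens the acetonide. The forward reaction is the esterification of a hindered secondary alcohol with an α-substituted acrylic acid.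

**Side-chain acid.** Acid **27** comes from ester **26**, which is cut at C2'–C1' to enol triflate **25** and carbon monoxide. Triflate **25** is derived from methyl ketone **24**, made through amide **23** from methyl (R)-glycerate acetonide **22**. The acrylate α-carbon is thus the glycerate ester carbon, and the stereocentre is bought. The forward sequence asks for a kinetic enolate at the methyl group that leaves the α-alkoxy centre alone.

**C15 oxygen and the isopropenyl unit.** Alcohol **21** goes back through diol **20** and silyl ether **19** to the isopropenyl compound **18** by allylic oxidation of C15. **18** is cut at C4=C3 to methyl ketone **17**, which is cut at C4–C15 to acid chloride **16** of acid **15**. C4 arrives from acetoacetate at the carboxyl level, so two one-carbon units must be added. Methyl by cuprate and methylene by a non-basic titanium–zinc reagent are chosen because O6 is β to the C4 carbonyl throughout. A direct α-alkoxy ketone would save the oxidation but rests on a less secure coupling.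

**Vinyl group and free acid.** Acid **15** is cut at C1=C2 to aldehyde **14**. **14** is obtained from lactone **13** in one acid treatment that removes the tert-butyl ester and the dimethyl acetal together. The aldehyde is neopentyl and cannot enolise, so methylenation is clean.

**Lactone and C6.** Lactone **13** is cut at O6–C12 to hydroxy diester **12**, and the C6 carbinol is taken back to ketone **11**. The hydrogen at C6 must enter on the face that carries the axial C14 methyl, which hydride reagents avoid. The forward step therefore uses electron-transfer reduction, which gives the equatorial alkoxide. C1 stays an acetal here because a free aldehyde would also be reduced. O8 is silylated so that only O6 can close onto C12.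

**C7–C11 bond.** Keto ester **11** is cut between C7 and C11 to silyl ether **8** and triflate **10**, made from methyl (R)-lactate **9**. C7 is the γ-carbon of the β-keto ester, so its dianion is the nucleophile. The triflate brings C11, C12 and C13 with C11 set by inversion.

**Protection.** **8** is the TBDPS ether of hydroxy ketone **7**. The group is put on before the alkylation so that O8 can neither eliminate as hydroxide nor capture the C12 ester, and it is chosen to survive trifluoroacetic acid.

**Ring.** Hydroxy ketone **7** is cut at C7–C8 to Michael adduct **6** and then at C5–C10 to enal **4** and tert-butyl acetoacetate **5**. Both are achiral and together contain every ring carbon with the right functional group. The price is an amine-catalysed conjugate addition that must create a quaternary carbon with face control.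

**Enal.** Enal **4** comes from allylic alcohol **3**, ester **2** and 1,1-dimethoxypropan-2-one **1** by olefination, reduction and oxidation.

## Roads not taken

**Alternative 1:** The ring would be cut at C6–C7 together with the lactone C–O bond.
- Forward step: CrCl2 converts the open-chain bromo ester aldehyde A1 into an allylchromium species that adds through C7 to the C6 aldehyde, and the resulting alkoxide closes onto the ester to give the α-methylene lactone A2.
- Merits: carbocycle and lactone form in one known operation, C6 and C7 are set together in a cyclic transition state, and no ketone reduction against the axial methyl is needed. In that respect it is better than the chosen plan.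
- Weak points: A1 must already hold C5, C8 and the quaternary C10 in an open chain, and its C5 centre is α to an aldehyde and β,γ-unsaturated, so it can epimerise or move into conjugation. A2 also has an exocyclic C11=C13 that the target lacks. It would have to be reduced from one face without touching the vinyl and isopropenyl groups, and C15 still needs oxidation.
- Comparison: the chosen plan sets against this a one-step ring assembly from two achiral compounds and a C11 centre taken from lactate.

**Alternative 2:** The ring would be cut at C9–C10 and C5–C6.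
- Forward step: a cationic oxazaborolidine (B-o-tolyl, from α,α-diphenylprolinol, activated by HNTf2) catalyses the Diels–Alder reaction of the formyl enoate A3 with the siloxydiene A4 to give cyclohexene A5.
- Merits: the reaction class is established for α-substituted enals, both partners are simple, and C10 and C5 are fixed trans to each other by the dienophile geometry. That is a firmer link between these two centres than the equilibration the chosen plan relies on.
- Weak points: A5 has its only ring oxygen at C7, whereas the target needs oxygen at C6 and C8 and a carbon substituent at C7. Correcting this means two regioselective α-oxidations, a carbon–carbon bond at the C7 carbonyl and three new stereocentres, with C6 and C8 hard to tell apart.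
- Comparison: the chosen plan delivers the C6/C8 oxygens and a nucleophilic C7 directly, and accepts a riskier key step in return.

**Alternative 3:** The ring would be cut at C5–C6.
- Forward step: Me2AlCl promotes the intramolecular carbonyl-ene reaction of the open-chain aldehyde A6, whose C5=C4 alkene carries two methyl groups, to give cyclohexanol A7.
- Merits: C5–C6 forms with the isopropenyl unit already in place, the C6 hydroxyl sits next to the C12 ester ready to lactonise, and neither a ketone reduction nor an ester-to-isopropenyl conversion is required. The late stage is shorter than in the chosen plan.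
- Weak points: A6 needs C7, C8, C10 and C11 set in an acyclic chain, including a quaternary carbon with two different alkenyl groups. Its C7 centre is α to the aldehyde under a Lewis acid. The relation of the new C5/C6 pair to C10 depends on the same small methyl-versus-alkenyl preference that troubles every route.
- Comparison: the chosen plan reaches the ring in four steps and pays for it with a longer sequence afterwards.

Key step: step 4

Assumption: the (R)-configured catalyst is assigned from the usual shielding model of diarylprolinol silyl ether iminium ions (attack on C10 of the E-iminium ion anti to the diphenyl(silyloxy)methyl group). If the sense proves opposite, the (S)-catalyst is used and nothing else changes.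

## Route

Step 1
Reactants: 1 1,1-dimethoxypropan-2-one
Product: 2 ethyl (E)-4,4-dimethoxy-3-methylbut-2-enoate
Conditions: (EtO)2P(O)CH2CO2Et, NaH, THF, 0 °C → rt
Reagents that add atoms: triethyl phosphonoacetate, CCOC(=O)CP(=O)(OCC)OCC
Why: Horner–Wadsworth–Emmons olefination of an activated ketone; the E isomer (ester trans to the acetal) should predominate and the Z isomer is removed by chromatography here or after step 2.

Step 2
Reactants: 2 ethyl (E)-4,4-dimethoxy-3-methylbut-2-enoate
Product: 3 (E)-4,4-dimethoxy-3-methylbut-2-en-1-ol
Conditions: i-Bu2AlH (2.2 equiv), CH2Cl2, −78 °C; aq. KNaC4H4O6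
Reagents that add atoms: none
Why: 1,2-reduction of the enoate by the aluminium hydride; the neutral tartrate work-up keeps the acetal.

Step 3
Reactants: 3 (E)-4,4-dimethoxy-3-methylbut-2-en-1-ol
Product: 4 (E)-4,4-dimethoxy-3-methylbut-2-enal
Conditions: MnO2, CH2Cl2, rt
Reagents that add atoms: none
Why: allylic oxidation on MnO2 under neutral conditions, so the acetal and the alkene geometry are kept.

Step 4
Reactants: 4 (E)-4,4-dimethoxy-3-methylbut-2-enal; 5 tert-butyl acetoacetate
Product: 7 tert-butyl (1R,2S,4R)-2-(dimethoxymethyl)-4-hydroxy-2-methyl-6-oxocyclohexane-1-carboxylate, via Michael adduct 6 (not isolated)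
Conditions: (R)-α,α-diphenylprolinol trimethylsilyl ether (20 mol %), PhCO2H (20 mol %), toluene, rt
Reagents that add atoms: none
Why: Proposed new method: the amine condenses with 4 to an E-configured iminium ion, the enol of 5 adds through C5 to C10 on the face away from the diphenyl(silyloxy)methyl group, and after hydrolysis of the enamine the methyl ketone enol of 6 attacks the C8 aldehyde; the closest known reaction type is the diarylprolinol silyl ether-catalysed Michael–aldol annulation of β-keto esters with β-monosubstituted enals, together with nitroalkane additions of the same catalysts to β,β-disubstituted enals, and the new element is a 1,3-dicarbonyl donor creating the quaternary carbon. The cyclohexanone closes by a 6-(enolendo)-exo-trig aldol addition. C10 is set by the catalyst, C5 by enolisation of the β-keto ester to the equatorial ester, and C8 in the chair-like closure, where two of the three unstrained arrangements (OH equatorial with C14 axial, or OH axial and hydrogen-bonded to an axial acetal) place O8 cis to C1; retro-aldol equilibration in toluene should favour the same isomer, the only one that can hold an O8–H···OMe contact. The step needs 1,4- instead of 1,2-addition, since condensation at C8 followed by oxa-electrocyclisation to a 2H-pyran is the usual fate of β,β-disubstituted enals with 1,3-dicarbonyl compounds; the bulk of the catalyst around the iminium carbon and the inductive pull of the acetal on C10 are what should secure it.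

Step 5
Reactants: 7 tert-butyl (1R,2S,4R)-2-(dimethoxymethyl)-4-hydroxy-2-methyl-6-oxocyclohexane-1-carboxylate
Product: 8 tert-butyl (1R,2S,4R)-4-[(tert-butyldiphenylsilyl)oxy]-2-(dimethoxymethyl)-2-methyl-6-oxocyclohexane-1-carboxylate
Conditions: t-BuPh2SiCl, imidazole, DMF, rt
Reagents that add atoms: tert-butyl(chloro)diphenylsilane, CC(C)(C)[Si](Cl)(c1ccccc1)c1ccccc1
Why: silylation of the unhindered equatorial C8 alcohol; it stops retro-aldol and dehydration, keeps O8 from the C12 ester later, and the diphenyl group is chosen to survive step 9.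

Step 6
Reactants: 9 methyl (R)-lactate
Product: 10 methyl (2R)-2-{[(trifluoromethyl)sulfonyl]oxy}propanoate
Conditions: Tf2O, 2,6-lutidine, CH2Cl2, −78 → 0 °C
Reagents that add atoms: trifluoromethanesulfonic anhydride, O=S(=O)(OS(=O)(=O)C(F)(F)F)C(F)(F)F
Why: O-sulfonylation of the α-hydroxy ester with retention (the C–O bond is not touched); the triflate is used without storage.

Step 7
Reactants: 8 tert-butyl (1R,2S,4R)-4-[(tert-butyldiphenylsilyl)oxy]-2-(dimethoxymethyl)-2-methyl-6-oxocyclohexane-1-carboxylate; 10 methyl (2R)-2-{[(trifluoromethyl)sulfonyl]oxy}propanoate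
Product: 11 tert-butyl (1R,2S,4R,5S)-4-[(tert-butyldiphenylsilyl)oxy]-2-(dimethoxymethyl)-5-[(2R)-1-methoxy-1-oxopropan-2-yl]-2-methyl-6-oxocyclohexane-1-carboxylate
Conditions: LiN(i-Pr)2 (2.2 equiv), THF, −78 → −40 °C; 10, −78 °C; AcOH
Reagents that add atoms: none
Why: γ-alkylation of the β-keto ester dianion at C7 by SN2 displacement of the α-triflyloxy ester; inversion at C11 gives the R centre (the descriptor is unchanged because the incoming carbon ranks below the ester carbon). C7 is attacked anti to the neighbouring silyloxy group, and the equatorial isomer formed is also the thermodynamic one while C7 remains α to the ketone; the silyloxy group lies near the enolate plane, which disfavours its elimination at low temperature.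

Step 8
Reactants: 11 tert-butyl (1R,2S,4R,5S)-4-[(tert-butyldiphenylsilyl)oxy]-2-(dimethoxymethyl)-5-[(2R)-1-methoxy-1-oxopropan-2-yl]-2-methyl-6-oxocyclohexane-1-carboxylate
Product: 13 tert-butyl ester of the 8-O-TBDPS 6,12-lactone carrying CH(OMe)2 at C10 (trans-fused; C5–C8 and C11 as in the target), via hydroxy diester 12 (not isolated)
Conditions: SmI2 (3 equiv), THF/MeOH, −78 → 0 °C; then pyridinium p-toluenesulfonate (cat.), toluene, 80 °C
Reagents that add atoms: none
Why: single-electron reduction of the chelated β-keto ester; in the ketyl and the derived organosamarium the oxygen with its metal takes the equatorial site away from the axial C14 methyl, so the proton enters axially and the equatorial (thermodynamic) C6 alcohol results. The C6 oxygen then closes onto the methyl ester (5-exo-trig) to the trans-fused γ-lactone; the tert-butyl ester could only give a β-lactone and stays.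

Step 9
Reactants: 13 tert-butyl ester of the 8-O-TBDPS 6,12-lactone carrying CH(OMe)2 at C10
Product: 14 aldehyde acid (8-O-TBDPS 6,12-lactone with C1 as CHO on C10 and C4 as CO2H on C5)
Conditions: CF3CO2H/CH2Cl2/H2O (10:10:1), 0 °C → rt
Reagents that add atoms: water, O
Why: acidolysis of the tert-butyl ester by alkyl–oxygen fission and hydrolysis of the dimethyl acetal in one operation; the lactone and the TBDPS ether tolerate aqueous trifluoroacetic acid for the time required.

Step 10
Reactants: 14 aldehyde acid
Product: 15 vinyl acid (8-O-TBDPS 6,12-lactone with C1=C2 vinyl on C10 and CO2H on C5)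
Conditions: Ph3PCH3Br, KN(SiMe3)2 (3 equiv each), THF, 0 °C → rt; dilute acid work-up
Reagents that add atoms: methyltriphenylphosphonium bromide, C[P+](c1ccccc1)(c1ccccc1)c1ccccc1.[Br-]
Why: Wittig methylenation of a non-enolisable neopentyl aldehyde; the first equivalent of ylide forms the carboxylate, which also protects C5 from deprotonation, and the lactone is inert to the non-stabilised ylide at this temperature.

Step 11
Reactants: 15 vinyl acid
Product: 17 C4 methyl ketone (C5-acetyl 8-O-TBDPS 6,12-lactone), via acid chloride 16 (not isolated)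
Conditions: (COCl)2, DMF (cat.), CH2Cl2, 0 °C → rt; then Me2CuLi (from MeLi, CuI), Et2O, −78 °C
Reagents that add atoms: lithium dimethylcuprate, [Li+].C[Cu-]C; oxalyl chloride (Cl of 16 only), ClC(=O)C(Cl)=O
Why: ketone synthesis by cuprate acylation of an acid chloride, which stops at the ketone and leaves the lactone alone; the reagent is only weakly basic, so the β-acyloxy ketone does not lose O6.

Step 12
Reactants: 17 C4 methyl ketone
Product: 18 C5-isopropenyl 8-O-TBDPS 6,12-lactone
Conditions: Zn, CH2Br2, TiCl4, THF/CH2Cl2, 0 °C → rt
Reagents that add atoms: dibromomethane, BrCBr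
Why: Takai–Lombardo methylenation; the non-basic geminal dimetal reagent methylenates the hindered ketone but not the lactone and avoids both C5 epimerisation and E1cB opening of the lactone.

Step 13
Reactants: 18 C5-isopropenyl 8-O-TBDPS 6,12-lactone
Product: 19 15-hydroxy compound (C5 3-hydroxyprop-1-en-2-yl, 8-O-TBDPS 6,12-lactone)
Conditions: SeO2 (0.5 equiv), t-BuOOH (3 equiv), CH2Cl2, 0 °C → rt
Reagents that add atoms: selenium dioxide, O=[Se]=O; tert-butyl hydroperoxide, CC(C)(C)OO
Why: SeO2-catalysed allylic hydroxylation (ene reaction, then [2,3]-sigmatropic shift); on an isopropenyl group the methyl reacts before the ring methine, and the vinyl group has no allylic hydrogen.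

Step 14
Reactants: 19 15-hydroxy compound
Product: 20 (3R,3aS,4R,6R,7S,7aS)-6-ethenyl-4-hydroxy-7-(3-hydroxyprop-1-en-2-yl)-3,6-dimethylhexahydro-1-benzofuran-2(3H)-one
Conditions: Bu4NF, AcOH, THF, rt
Reagents that add atoms: none
Why: fluoride cleavage of the silyl ether, buffered with acetic acid so that the lactone is not opened.

Step 15
Reactants: 20 (3R,3aS,4R,6R,7S,7aS)-6-ethenyl-4-hydroxy-7-(3-hydroxyprop-1-en-2-yl)-3,6-dimethylhexahydro-1-benzofuran-2(3H)-one
Product: 21 15-O-TBS ether of 20 (C8 hydroxyl free)
Conditions: t-BuMe2SiCl (1.1 equiv), imidazole, CH2Cl2, 0 °C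
Reagents that add atoms: tert-butyl(chloro)dimethylsilane, CC(C)(C)[Si](C)(C)Cl
Why: selective silylation of the primary allylic alcohol over the secondary C8 hydroxyl, which is flanked by the ring-fusion carbon.

Step 16
Reactants: 22 methyl (R)-2,2-dimethyl-1,3-dioxolane-4-carboxylate
Product: 23 (4R)-N-methoxy-N,2,2-trimethyl-1,3-dioxolane-4-carboxamide
Conditions: MeNH(OMe)·HCl, i-PrMgCl, THF, −20 °C
Reagents that add atoms: N,O-dimethylhydroxylamine hydrochloride, CNOC.Cl
Why: aminolysis of the ester by the magnesium amide to the N-methoxy-N-methylamide; the α-alkoxy centre is not deprotonated at this temperature.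

Step 17
Reactants: 23 (4R)-N-methoxy-N,2,2-trimethyl-1,3-dioxolane-4-carboxamide
Product: 24 1-[(4R)-2,2-dimethyl-1,3-dioxolan-4-yl]ethan-1-one
Conditions: MeMgBr, THF, −78 → 0 °C; aq. NH4Cl
Reagents that add atoms: methylmagnesium bromide, C[Mg]Br
Why: Grignard addition to the N-methoxy-N-methylamide; the chelated tetrahedral intermediate prevents a second addition, and the cold neutral quench protects the α-centre.

Step 18
Reactants: 24 1-[(4R)-2,2-dimethyl-1,3-dioxolan-4-yl]ethan-1-one
Product: 25 1-[(4R)-2,2-dimethyl-1,3-dioxolan-4-yl]ethenyl trifluoromethanesulfonate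
Conditions: KN(SiMe3)2, THF, −78 °C; PhNTf2
Reagents that add atoms: N-phenylbis(trifluoromethanesulfonimide), O=S(=O)(N(c1ccccc1)S(=O)(=O)C(F)(F)F)C(F)(F)F
Why: kinetic deprotonation at the methyl group by the hindered amide base and O-triflation of the enolate; the more hindered α-alkoxy methine is left alone, so the stereocentre is kept.

Step 19
Reactants: 25 1-[(4R)-2,2-dimethyl-1,3-dioxolan-4-yl]ethenyl trifluoromethanesulfonate
Product: 26 methyl 2-[(4S)-2,2-dimethyl-1,3-dioxolan-4-yl]prop-2-enoate
Conditions: Pd(OAc)2 (5 mol %), PPh3 (10 mol %), CO (1 atm), MeOH, Et3N, DMF, 40 °C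
Reagents that add atoms: carbon monoxide, [C-]#[O+]; methanol, CO
Why: palladium-catalysed methoxycarbonylation of an enol triflate (oxidative addition to zerovalent palladium, CO insertion, methanolysis); the descriptor changes from R to S only because the ring CH2O carbon now outranks the alkene carbon.

Step 20
Reactants: 26 methyl 2-[(4S)-2,2-dimethyl-1,3-dioxolan-4-yl]prop-2-enoate
Product: 27 2-[(4S)-2,2-dimethyl-1,3-dioxolan-4-yl]prop-2-enoic acid
Conditions: LiOH, THF/H2O, 0 °C → rt; dilute HCl to pH 4, 0 °C
Reagents that add atoms: lithium hydroxide, [Li+].[OH-]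
Why: saponification; the stereocentre is attached to the α-carbon and is not vinylogously acidic, and the brief mild acidification spares the acetonide.

Step 21
Reactants: 21 15-O-TBS ether of 20; 27 2-[(4S)-2,2-dimethyl-1,3-dioxolan-4-yl]prop-2-enoic acid
Product: 29 15-O-TBS 3',4'-O-isopropylidene derivative of the target, via mixed anhydride 28 (not isolated)
Conditions: 2,4,6-Cl3C6H2COCl, Et3N, THF, rt; then 21, 4-(dimethylamino)pyridine, toluene, rt
Reagents that add atoms: 2,4,6-trichlorobenzoyl chloride (atoms of 28 only), O=C(Cl)c1c(Cl)cc(Cl)cc1Cl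
Why: Yamaguchi esterification; the acylpyridinium formed from the mixed anhydride acylates the hindered C8 hydroxyl, the only free one.

Step 22
Reactants: 29 15-O-TBS 3',4'-O-isopropylidene derivative of the target
Product: 30 (3R,3aS,4R,6R,7S,7aS)-6-ethenyl-7-(3-hydroxyprop-1-en-2-yl)-3,6-dimethyl-2-oxooctahydro-1-benzofuran-4-yl (3S)-3,4-dihydroxy-2-methylidenebutanoate
Conditions: AcOH/H2O/THF (3:1:1), 40 °C
Reagents that add atoms: none
Why: acid hydrolysis of the terminal acetonide and of the primary silyl ether in one step; an acidic medium is used because the free side-chain diol lactonises onto its own ester, with loss of the C8 alcohol, under base.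

## Compound list

1 | 1,1-dimethoxypropan-2-one | COC(OC)C(C)=O | starting material
2 | ethyl (E)-4,4-dimethoxy-3-methylbut-2-enoate | COC(OC)/C(C)=C/C(=O)OCC | intermediate
3 | (E)-4,4-dimethoxy-3-methylbut-2-en-1-ol | COC(OC)/C(C)=C/CO | intermediate
4 | (E)-4,4-dimethoxy-3-methylbut-2-enal | COC(OC)/C(C)=C/C=O | intermediate
5 | tert-butyl acetoacetate | CC(=O)CC(=O)OC(C)(C)C | starting material
6 | tert-butyl (3S)-2-acetyl-3-(dimethoxymethyl)-3-methyl-5-oxopentanoate (Michael adduct, C2 epimers) | COC(OC)[C@@](C(C(C)=O)C(=O)OC(C)(C)C)(C)CC=O | intermediate (not isolated)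
7 | tert-butyl (1R,2S,4R)-2-(dimethoxymethyl)-4-hydroxy-2-methyl-6-oxocyclohexane-1-carboxylate | COC(OC)[C@@]1(C)C[C@@H](O)CC(=O)[C@@H]1C(=O)OC(C)(C)C | intermediate
8 | tert-butyl (1R,2S,4R)-4-[(tert-butyldiphenylsilyl)oxy]-2-(dimethoxymethyl)-2-methyl-6-oxocyclohexane-1-carboxylate | COC(OC)[C@@]1(C)C[C@@H](O[Si](c2ccccc2)(c2ccccc2)C(C)(C)C)CC(=O)[C@@H]1C(=O)OC(C)(C)C | intermediate
9 | methyl (R)-lactate | C[C@@H](O)C(=O)OC | starting material
10 | methyl (2R)-2-{[(trifluoromethyl)sulfonyl]oxy}propanoate | C[C@@H](OS(=O)(=O)C(F)(F)F)C(=O)OC | intermediate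
11 | tert-butyl (1R,2S,4R,5S)-4-[(tert-butyldiphenylsilyl)oxy]-2-(dimethoxymethyl)-5-[(2R)-1-methoxy-1-oxopropan-2-yl]-2-methyl-6-oxocyclohexane-1-carboxylate | COC(OC)[C@@]1(C)C[C@@H](O[Si](c2ccccc2)(c2ccccc2)C(C)(C)C)[C@H]([C@@H](C)C(=O)OC)C(=O)[C@@H]1C(=O)OC(C)(C)C | intermediate
12 | hydroxy diester: 11 with the C6 ketone reduced to the equatorial alcohol (O6 trans to the C5 and C7 substituents) | COC(OC)[C@@]1(C)C[C@@H](O[Si](c2ccccc2)(c2ccccc2)C(C)(C)C)[C@H]([C@@H](C)C(=O)OC)[C@@H](O)[C@@H]1C(=O)OC(C)(C)C | intermediate (not isolated)
13 | tert-butyl ester of the 8-O-TBDPS trans-fused 6,12-lactone carrying CH(OMe)2 at C10 (11R; ring centres as in the target) | COC(OC)[C@@]1(C)C[C@@H](O[Si](c3ccccc3)(c3ccccc3)C(C)(C)C)[C@H]2[C@@H](OC(=O)[C@@H]2C)[C@@H]1C(=O)OC(C)(C)C | intermediate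
14 | aldehyde acid: 8-O-TBDPS 6,12-lactone with CHO on C10 and CO2H on C5 | O=C[C@@]1(C)C[C@@H](O[Si](c3ccccc3)(c3ccccc3)C(C)(C)C)[C@H]2[C@@H](OC(=O)[C@@H]2C)[C@@H]1C(=O)O | intermediate
15 | vinyl acid: 8-O-TBDPS 6,12-lactone with vinyl on C10 and CO2H on C5 | C=C[C@@]1(C)C[C@@H](O[Si](c3ccccc3)(c3ccccc3)C(C)(C)C)[C@H]2[C@@H](OC(=O)[C@@H]2C)[C@@H]1C(=O)O | intermediate
16 | acid chloride of 15 | C=C[C@@]1(C)C[C@@H](O[Si](c3ccccc3)(c3ccccc3)C(C)(C)C)[C@H]2[C@@H](OC(=O)[C@@H]2C)[C@@H]1C(=O)Cl | intermediate (not isolated)
17 | C4 methyl ketone: C5-acetyl 8-O-TBDPS 6,12-lactone | C=C[C@@]1(C)C[C@@H](O[Si](c3ccccc3)(c3ccccc3)C(C)(C)C)[C@H]2[C@@H](OC(=O)[C@@H]2C)[C@@H]1C(C)=O | intermediate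
18 | C5-isopropenyl 8-O-TBDPS 6,12-lactone | C=C[C@@]1(C)C[C@@H](O[Si](c3ccccc3)(c3ccccc3)C(C)(C)C)[C@H]2[C@@H](OC(=O)[C@@H]2C)[C@@H]1C(C)=C | intermediate
19 | 15-hydroxy compound: C5 3-hydroxyprop-1-en-2-yl 8-O-TBDPS 6,12-lactone | C=C[C@@]1(C)C[C@@H](O[Si](c3ccccc3)(c3ccccc3)C(C)(C)C)[C@H]2[C@@H](OC(=O)[C@@H]2C)[C@@H]1C(=C)CO | intermediate
20 | (3R,3aS,4R,6R,7S,7aS)-6-ethenyl-4-hydroxy-7-(3-hydroxyprop-1-en-2-yl)-3,6-dimethylhexahydro-1-benzofuran-2(3H)-one | C=C[C@@]1(C)C[C@@H](O)[C@H]2[C@@H](OC(=O)[C@@H]2C)[C@@H]1C(=C)CO | intermediate
21 | 15-O-TBS ether of 20 (C8 hydroxyl free) | C=C[C@@]1(C)C[C@@H](O)[C@H]2[C@@H](OC(=O)[C@@H]2C)[C@@H]1C(=C)CO[Si](C)(C)C(C)(C)C | intermediate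
22 | methyl (R)-2,2-dimethyl-1,3-dioxolane-4-carboxylate | COC(=O)[C@H]1COC(C)(C)O1 | starting material
23 | (4R)-N-methoxy-N,2,2-trimethyl-1,3-dioxolane-4-carboxamide | CON(C)C(=O)[C@H]1COC(C)(C)O1 | intermediate
24 | 1-[(4R)-2,2-dimethyl-1,3-dioxolan-4-yl]ethan-1-one | CC(=O)[C@H]1COC(C)(C)O1 | intermediate
25 | 1-[(4R)-2,2-dimethyl-1,3-dioxolan-4-yl]ethenyl trifluoromethanesulfonate | C=C(OS(=O)(=O)C(F)(F)F)[C@H]1COC(C)(C)O1 | intermediate
26 | methyl 2-[(4S)-2,2-dimethyl-1,3-dioxolan-4-yl]prop-2-enoate | C=C(C(=O)OC)[C@H]1COC(C)(C)O1 | intermediate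
27 | 2-[(4S)-2,2-dimethyl-1,3-dioxolan-4-yl]prop-2-enoic acid | C=C(C(=O)O)[C@H]1COC(C)(C)O1 | intermediate
28 | 2-[(4S)-2,2-dimethyl-1,3-dioxolan-4-yl]prop-2-enoic 2,4,6-trichlorobenzoic anhydride | C=C(C(=O)OC(=O)c1c(Cl)cc(Cl)cc1Cl)[C@H]1COC(C)(C)O1 | intermediate (not isolated)
29 | 15-O-TBS 3',4'-O-isopropylidene derivative of the target | C=C[C@@]1(C)C[C@@H](OC(=O)C(=C)[C@H]3COC(C)(C)O3)[C@H]2[C@@H](OC(=O)[C@@H]2C)[C@@H]1C(=C)CO[Si](C)(C)C(C)(C)C | intermediate
30 | (3R,3aS,4R,6R,7S,7aS)-6-ethenyl-7-(3-hydroxyprop-1-en-2-yl)-3,6-dimethyl-2-oxooctahydro-1-benzofuran-4-yl (3S)-3,4-dihydroxy-2-methylidenebutanoate | C=C[C@@]1(C)C[C@@H](OC(=O)C(=C)[C@H](O)CO)[C@H]2[C@@H](OC(=O)[C@@H]2C)[C@@H]1C(=C)CO | target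

## Step count and least certain steps

Total: 22 steps. Longest linear sequence: 16 steps (steps 1–5, 7–15, 21, 22).

**Step 4 (key step, proposed new method).**
- What may go wrong: 1,2-addition and condensation at C8 in place of conjugate addition, because the β-carbon is fully substituted.
- Facial selectivity at C10 may be poor, because methyl and dimethoxymethyl are similar in size and the iminium ion can scramble its geometry through the dienamine.
- The relay from C10 to C8 may be incomplete, because the preference for the acetal over the methyl in the equatorial site is small.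
- Fallback (known chemistry): it sets out from 5 and returns at 8. The precedented annulation of 5 with commercial (E)-4,4-dimethoxybut-2-enal under the same catalyst gives, through the Michael adduct F1, the all-equatorial hydroxy ketone F2, which lacks C14. Silylation gives the TBDPS ether F3. Selenenylation (PhSeCl, pyridine) gives the selenide F4, and oxidation (H2O2) with syn-elimination gives the enone F5, in which only C8 is stereogenic; F2 must therefore be diastereomerically pure. Me2CuLi then adds to C10 anti to the silyloxy group (the trans-3,5 preference of 5-substituted cyclohexenones), and protonation of the β-keto ester enolate gives 8. This makes C10 by a known cuprate addition and also removes the dependence on the C10-to-C8 relay.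

**Step 7.**
- What may go wrong: proton transfer to the strongly basic dianion or elimination of the secondary triflate to an acrylate, in place of substitution. Loss of the silyloxy group from the C7 enolate is possible if the mixture warms.

**Step 8.**
- What may go wrong: protonation of the reduced C6 centre from the equatorial side, giving the axial alcohol and hence the cis-fused lactone, if the samarium-bound oxygen does not control the geometry. Once C6 is reduced, C7 can no longer be corrected.
- Fallback: it sets out from 11 and returns at 13. LiBH(s-Bu)3 is used deliberately to give the axial C6 alcohol F6, which closes to the cis-fused lactone F7. LiOH opens it to the hydroxy acid F8, and a Mitsunobu lactonisation (PPh3, diisopropyl azodicarboxylate) closes the ring with inversion at C6.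

**Step 13.**
- What may go wrong: over-oxidation to the enal, competing oxidation at the C5 methine, and incomplete conversion.
- Fallback: it sets out from 18 and returns at 19. Ene-type chlorination with Ca(OCl)2 and solid CO2 in CH2Cl2/H2O gives the allylic chloride F9. CsOAc in DMF gives the acetate F10, and K2CO3 in MeOH frees the alcohol.

**Step 18.**
- What may go wrong: enolisation toward the α-alkoxy carbon, which would erode the stereocentre or open the dioxolane.
- Fallback: it sets out from 22 and returns at 26. i-Bu2AlH at −78 °C gives the aldehyde F11. Ohira–Bestmann homologation gives the alkyne F12. Markovnikov methoxycarbonylation (Pd(OAc)2, 2-pyridyldiphenylphosphine, MeSO3H, CO, MeOH) then gives the ester.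

## Further compounds

F1 | step 4 | tert-butyl (3S)-2-acetyl-3-(dimethoxymethyl)-5-oxopentanoate (Michael adduct without C14) | COC(OC)[C@@H](CC=O)C(C(C)=O)C(=O)OC(C)(C)C
F2 | step 4 | tert-butyl 2-(dimethoxymethyl)-4-hydroxy-6-oxocyclohexane-1-carboxylate (all-equatorial, no C14) | COC(OC)[C@H]1C[C@@H](O)CC(=O)[C@@H]1C(=O)OC(C)(C)C
F3 | step 4 | TBDPS ether of F2 | COC(OC)[C@H]1C[C@@H](O[Si](c2ccccc2)(c2ccccc2)C(C)(C)C)CC(=O)[C@@H]1C(=O)OC(C)(C)C
F4 | step 4 | 1-phenylselanyl derivative of F3 (selenium on the ester-bearing carbon) | COC(OC)[C@H]1C[C@@H](O[Si](c2ccccc2)(c2ccccc2)C(C)(C)C)CC(=O)C1([Se]c3ccccc3)C(=O)OC(C)(C)C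
F5 | step 4 | tert-butyl (4R)-4-[(tert-butyldiphenylsilyl)oxy]-2-(dimethoxymethyl)-6-oxocyclohex-1-ene-1-carboxylate | COC(OC)C1=C(C(=O)OC(C)(C)C)C(=O)C[C@H](O[Si](c2ccccc2)(c2ccccc2)C(C)(C)C)C1
F6 | step 8 | C6 epimer of 12 (axial C6 alcohol) | COC(OC)[C@@]1(C)C[C@@H](O[Si](c2ccccc2)(c2ccccc2)C(C)(C)C)[C@H]([C@@H](C)C(=O)OC)[C@H](O)[C@@H]1C(=O)OC(C)(C)C
F7 | step 8 | C6 epimer of 13 (cis-fused lactone) | COC(OC)[C@@]1(C)C[C@@H](O[Si](c3ccccc3)(c3ccccc3)C(C)(C)C)[C@H]2[C@H](OC(=O)[C@@H]2C)[C@@H]1C(=O)OC(C)(C)C
F8 | step 8 | hydroxy acid from F7 (axial C6 alcohol, free C12 acid) | COC(OC)[C@@]1(C)C[C@@H](O[Si](c2ccccc2)(c2ccccc2)C(C)(C)C)[C@H]([C@@H](C)C(=O)O)[C@H](O)[C@@H]1C(=O)OC(C)(C)C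
F9 | step 13 | allylic chloride: 18 with C15 as CH2Cl | C=C[C@@]1(C)C[C@@H](O[Si](c3ccccc3)(c3ccccc3)C(C)(C)C)[C@H]2[C@@H](OC(=O)[C@@H]2C)[C@@H]1C(=C)CCl
F10 | step 13 | acetate of 19 | C=C[C@@]1(C)C[C@@H](O[Si](c3ccccc3)(c3ccccc3)C(C)(C)C)[C@H]2[C@@H](OC(=O)[C@@H]2C)[C@@H]1C(=C)COC(C)=O
F11 | step 18 | (R)-2,2-dimethyl-1,3-dioxolane-4-carbaldehyde | O=C[C@H]1COC(C)(C)O1
F12 | step 18 | (S)-4-ethynyl-2,2-dimethyl-1,3-dioxolane | C#C[C@H]1COC(C)(C)O1
A1 | alternative 1 | open-chain bromo ester aldehyde (methyl (Z)-2-(bromomethyl)enoate with C6 aldehyde) | O=C[C@H](C(C)=C)[C@@](C)(C=C)C[C@@H](O[Si](C)(C)C(C)(C)C)/C=C(\CBr)C(=O)OC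
A2 | alternative 1 | trans-fused α-methylene lactone on the cyclohexane | C=C[C@@]1(C)C[C@@H](O[Si](C)(C)C(C)(C)C)[C@H]2[C@@H](OC(=O)C2=C)[C@@H]1C(C)=C
A3 | alternative 2 | ethyl (E)-3-methyl-4-oxobut-2-enoate (formyl enoate) | CCOC(=O)/C=C(\C)C=O
A4 | alternative 2 | 2-(triisopropylsilyloxy)buta-1,3-diene | C=CC(=C)O[Si](C(C)C)(C(C)C)C(C)C
A5 | alternative 2 | cyclohexene silyl enol ether with trans C10 formyl and C5 ester | O=C[C@@]1(C)CC=C(O[Si](C(C)C)(C(C)C)C(C)C)C[C@@H]1C(=O)OCC
A6 | alternative 3 | open-chain C6 aldehyde with the dimethyl-substituted C5=C4 alkene | C=C[C@](C)(C=C(C)C)C[C@@H](O[Si](C)(C)C(C)(C)C)[C@@H](C=O)[C@@H](C)C(=O)OC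
A7 | alternative 3 | cyclohexanol with trans C6 hydroxyl and C5 isopropenyl | C=C[C@@]1(C)C[C@@H](O[Si](C)(C)C(C)(C)C)[C@H]([C@@H](C)C(=O)OC)[C@@H](O)[C@@H]1C(C)=C
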